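**Retrosynthetic overview**
- The target comes from fluoride desilylation of a tris-silyl ether. Its two carbinols are set separately by catalyst-controlled reductions of aryl ketones: the (R)-carbinol by a ketoreductase and the (S)-carbinol by an oxazaborolidine (CBS) reduction.
- Both aryl ketones come from one arylmagnesium bromide made once from silyl-protected 4-bromoguaiacol. It is used in a Negishi acylation on the acid side and a Weinreb ketone synthesis on the ester side of a trans-tetrahydrofuran-3,4-dicarboxylic acid monoester.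
- The trans hemiester comes from epimerisation of the cis hemiester, which is made by alkaloid-catalysed desymmetrising methanolysis of the meso anhydride (first stereocentres).
- Ring order: the tetrahydrofuran ring is made first (hydrogenation of a furan-3,4-diester); the bicyclic anhydride ring is closed and reopened; no ring is formed afterwards.

Assumption: the facial sense of the alkaloid-catalysed methanolysis in step 4 is taken from the carbocyclic meso-anhydride series (recalled, not verified for this oxa-anhydride); should the antipode form, the pseudoenantiomeric catalyst (DHQD)2AQN replaces (DHQ)2AQN and nothing else changes.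

**Route**

Step 1
Reactants: 1 dimethyl furan-3,4-dicarboxylate
Product: 2 dimethyl (3R,4S)-tetrahydrofuran-3,4-dicarboxylate (cis; meso)
Conditions: H2 (50 bar), 5% Rh/Al2O3, MeOH, 50 °C
Reagents that add atoms: none
Why: Heterogeneous catalytic hydrogenation adds hydrogen from the catalyst face (syn addition), giving the cis diester, which is meso, so no target stereocentre is fixed yet.

Step 2
Reactants: 2 dimethyl (3R,4S)-tetrahydrofuran-3,4-dicarboxylate
Product: 3 (3R,4S)-tetrahydrofuran-3,4-dicarboxylic acid (cis; meso)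
Conditions: aq. HCl (3 M), reflux; evaporate to dryness
Reagents that add atoms: water, O
Why: Acid-catalysed ester hydrolysis proceeds without enolate formation, so the cis relationship is kept.

Step 3
Reactants: 3 (3R,4S)-tetrahydrofuran-3,4-dicarboxylic acid
Product: 4 (3aR,6aS)-tetrahydro-1H,3H-furo[3,4-c]furan-1,3-dione (cis-fused meso anhydride)
Conditions: Ac2O, reflux; strip volatiles, crystallise
Reagents that add atoms: none
Why: Dehydrative cyclisation gives the five-membered cyclic anhydride, which can only be cis-fused, so any trans diacid is funnelled to the same meso compound.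

Step 4
Reactants: 4 (3aR,6aS)-tetrahydro-1H,3H-furo[3,4-c]furan-1,3-dione
Product: 5 (3R,4S)-4-(methoxycarbonyl)tetrahydrofuran-3-carboxylic acid (cis hemiester)
Conditions: (DHQ)2AQN (hydroquinine anthraquinone-1,4-diyl diether, 10 mol %), MeOH (10 equiv), Et2O, −30 °C; catalyst removed by aq. HCl wash
Reagents that add atoms: methanol, CO
Why: Cinchona-alkaloid-catalysed enantioselective alcoholysis (desymmetrisation of a meso anhydride) directs methanol to one of the two enantiotopic carbonyls by chiral general-base catalysis, fixing both ring stereocentres from achiral material.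

Step 5
Reactants: 5 (3R,4S)-4-(methoxycarbonyl)tetrahydrofuran-3-carboxylic acid
Product: 6 (3R,4R)-4-(methoxycarbonyl)tetrahydrofuran-3-carboxylic acid (trans hemiester)
Conditions: NaOMe (3 equiv), MeOH, reflux; then aq. HCl to pH 2, 0 °C; recrystallise
Reagents that add atoms: none
Why: Thermodynamic epimerisation through the ester enolate inverts only the ester-bearing carbon (the C–H next to the carboxylate is not acidic), giving the more stable trans isomer while the acid-bearing stereocentre from step 4 is untouched.

Step 6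
Reactants: 7 4-bromo-2-methoxyphenol
Product: 8 (4-bromo-2-methoxyphenoxy)triisopropylsilane
Conditions: TIPSCl, imidazole, DMF, rt
Reagents that add atoms: triisopropylsilyl chloride (TIPSCl), CC(C)[Si](Cl)(C(C)C)C(C)C
Why: Silyl ether formation masks the phenol with a group that survives Grignard and zinc reagents and neutral buffer and is removed by fluoride at the end.

Step 7
Reactants: 8 (4-bromo-2-methoxyphenoxy)triisopropylsilane
Product: 9 [3-methoxy-4-(triisopropylsilyloxy)phenyl]magnesium bromide (titrated THF solution, kept under argon and drawn on in steps 8 and 12)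
Conditions: Mg turnings (cat. I2), THF, 40 °C; titrate, store under Ar
Reagents that add atoms: magnesium, [Mg]
Why: Grignard formation by oxidative insertion of magnesium into the aryl C–Br bond is clean for this electron-rich aryl bromide, and the hindered aryl silyl ether is inert to the reagent, so one batch serves both acylations.

Step 8
Reactants: 6 (3R,4R)-4-(methoxycarbonyl)tetrahydrofuran-3-carboxylic acid; 9 [3-methoxy-4-(triisopropylsilyloxy)phenyl]magnesium bromide
Product: 12 methyl (3R,4R)-4-[3-methoxy-4-(triisopropylsilyloxy)benzoyl]tetrahydrofuran-3-carboxylate, via acid chloride 10 (not isolated), via arylzinc chloride 11 (not isolated)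
Conditions: 6, (COCl)2, cat. DMF, CH2Cl2, 0 °C to rt, evaporate; 9 (1.2 equiv), ZnCl2, THF, 0 °C; combine, Pd(PPh3)4 (3 mol %), THF, 0 °C to rt
Reagents that add atoms: none
Why: Negishi acylation (zerovalent palladium couples the acyl chloride with the arylzinc chloride) is selective for the acid chloride over the methyl ester and is non-basic, so the trans ring stereocentres are not epimerised.

Step 9
Reactants: 12 methyl (3R,4R)-4-[3-methoxy-4-(triisopropylsilyloxy)benzoyl]tetrahydrofuran-3-carboxylate
Product: 13 methyl (3R,4R)-4-{(R)-hydroxy[3-methoxy-4-(triisopropylsilyloxy)phenyl]methyl}tetrahydrofuran-3-carboxylate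
Conditions: (R)-selective ketoreductase (NADPH-dependent alcohol dehydrogenase class, picked from a KRED panel for the (R)-carbinol), NADP+ (cat.), i-PrOH (15% v/v), DMSO (5%), KH2PO4/K2HPO4 buffer pH 7.0, MgSO4 (2 mM), 30 °C
Reagents that add atoms: none
Why: Biocatalytic asymmetric ketone reduction delivers hydride from NADPH to one carbonyl face under enzyme control, not substrate control, setting the (R)-carbinol at neutral pH, where the ketone α-centre already sits in its preferred trans arrangement and the trans hydroxy ester does not lactonise.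

Step 10
Reactants: 13 methyl (3R,4R)-4-{(R)-hydroxy[3-methoxy-4-(triisopropylsilyloxy)phenyl]methyl}tetrahydrofuran-3-carboxylate
Product: 14 methyl (3R,4R)-4-{(R)-(tert-butyldimethylsilyloxy)[3-methoxy-4-(triisopropylsilyloxy)phenyl]methyl}tetrahydrofuran-3-carboxylate
Conditions: TBSOTf, 2,6-lutidine, CH2Cl2, −78 to 0 °C
Reagents that add atoms: tert-butyldimethylsilyl triflate (TBSOTf), CC(C)(C)[Si](C)(C)OS(=O)(=O)C(F)(F)F
Why: Silyl ether formation under weakly basic conditions protects the carbinol without epimerisation and blocks lactonisation in the organometallic steps that follow.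

Step 11
Reactants: 14 methyl (3R,4R)-4-{(R)-(tert-butyldimethylsilyloxy)[3-methoxy-4-(triisopropylsilyloxy)phenyl]methyl}tetrahydrofuran-3-carboxylate
Product: 15 (3R,4R)-4-{(R)-(tert-butyldimethylsilyloxy)[3-methoxy-4-(triisopropylsilyloxy)phenyl]methyl}-N-methoxy-N-methyltetrahydrofuran-3-carboxamide
Conditions: MeNH(OMe)·HCl (3 equiv), i-PrMgCl (6 equiv), THF, −20 to 0 °C
Reagents that add atoms: N,O-dimethylhydroxylamine hydrochloride, CNOC.Cl
Why: Weinreb amide formation by aminolysis of the ester with the chloromagnesium amide is direct, and the only enolisable centre left prefers the trans arrangement it already has.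

Step 12
Reactants: 15 (3R,4R)-4-{(R)-(tert-butyldimethylsilyloxy)[3-methoxy-4-(triisopropylsilyloxy)phenyl]methyl}-N-methoxy-N-methyltetrahydrofuran-3-carboxamide; 9 [3-methoxy-4-(triisopropylsilyloxy)phenyl]magnesium bromide
Product: 16 {(3R,4R)-4-{(R)-(tert-butyldimethylsilyloxy)[3-methoxy-4-(triisopropylsilyloxy)phenyl]methyl}tetrahydrofuran-3-yl}[3-methoxy-4-(triisopropylsilyloxy)phenyl]methanone
Conditions: 9 (2 equiv), THF, 0 °C to rt; aq. NH4Cl
Reagents that add atoms: none
Why: Weinreb ketone synthesis stops at the ketone because the Grignard adduct is a stable magnesium chelate that collapses only on work-up, and the silyl ethers are inert to the Grignard reagent.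

Step 13
Reactants: 16 {(3R,4R)-4-{(R)-(tert-butyldimethylsilyloxy)[3-methoxy-4-(triisopropylsilyloxy)phenyl]methyl}tetrahydrofuran-3-yl}[3-methoxy-4-(triisopropylsilyloxy)phenyl]methanone
Product: 17 (S)-{(3R,4R)-4-{(R)-(tert-butyldimethylsilyloxy)[3-methoxy-4-(triisopropylsilyloxy)phenyl]methyl}tetrahydrofuran-3-yl}[3-methoxy-4-(triisopropylsilyloxy)phenyl]methanol
Conditions: Me-CBS (1-methyl-3,3-diphenyltetrahydro-1H,3H-pyrrolo[1,2-c][1,3,2]oxazaborole, 0.3 equiv) as the single enantiomer that gives the (S)-carbinol, BH3·SMe2, THF, −20 °C; MeOH quench, aqueous work-up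
Reagents that add atoms: none
Why: Corey–Bakshi–Shibata reduction with the chosen catalyst enantiomer delivers hydride to the face giving the (S)-carbinol (aryl as the large group), so this carbinol, whose relative configuration to its ring carbon is opposite to that of the first, is set by the catalyst independently of step 9.

Step 14
Reactants: 17 (S)-{(3R,4R)-4-{(R)-(tert-butyldimethylsilyloxy)[3-methoxy-4-(triisopropylsilyloxy)phenyl]methyl}tetrahydrofuran-3-yl}[3-methoxy-4-(triisopropylsilyloxy)phenyl]methanol
Product: 18 (S)-(4-hydroxy-3-methoxyphenyl){(3R,4R)-4-[(R)-hydroxy(4-hydroxy-3-methoxyphenyl)methyl]tetrahydrofuran-3-yl}methanol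
Conditions: TBAF (5 equiv), AcOH (5 equiv), THF, 0 °C to rt
Reagents that add atoms: none
Why: Fluoride-mediated global desilylation cleaves both aryl TIPS ethers and the benzylic TBS ether under buffered, non-acidic conditions, so the acid-sensitive p-hydroxybenzylic alcohols survive and no stereocentre is touched.

**Compound list**

1 | dimethyl furan-3,4-dicarboxylate | COC(=O)c1cocc1C(=O)OC | starting material
2 | dimethyl (3R,4S)-tetrahydrofuran-3,4-dicarboxylate (cis, meso) | COC(=O)[C@H]1COC[C@H]1C(=O)OC | intermediate
3 | (3R,4S)-tetrahydrofuran-3,4-dicarboxylic acid (cis, meso) | OC(=O)[C@H]1COC[C@H]1C(=O)O | intermediate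
4 | (3aR,6aS)-tetrahydro-1H,3H-furo[3,4-c]furan-1,3-dione (meso anhydride) | O=C1OC(=O)[C@H]2COC[C@@H]12 | intermediate
5 | (3R,4S)-4-(methoxycarbonyl)tetrahydrofuran-3-carboxylic acid (cis hemiester) | OC(=O)[C@H]1COC[C@H]1C(=O)OC | intermediate
6 | (3R,4R)-4-(methoxycarbonyl)tetrahydrofuran-3-carboxylic acid (trans hemiester) | OC(=O)[C@H]1COC[C@@H]1C(=O)OC | intermediate
7 | 4-bromo-2-methoxyphenol | COc1cc(Br)ccc1O | starting material
8 | (4-bromo-2-methoxyphenoxy)triisopropylsilane | COc1cc(Br)ccc1O[Si](C(C)C)(C(C)C)C(C)C | intermediate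
9 | [3-methoxy-4-(triisopropylsilyloxy)phenyl]magnesium bromide (titrated THF solution) | COc1cc([Mg]Br)ccc1O[Si](C(C)C)(C(C)C)C(C)C | intermediate
10 | methyl (3R,4R)-4-(chlorocarbonyl)tetrahydrofuran-3-carboxylate (acid chloride, not isolated) | ClC(=O)[C@H]1COC[C@@H]1C(=O)OC | intermediate
11 | [3-methoxy-4-(triisopropylsilyloxy)phenyl]zinc chloride (not isolated) | COc1cc([Zn]Cl)ccc1O[Si](C(C)C)(C(C)C)C(C)C | intermediate
12 | methyl (3R,4R)-4-[3-methoxy-4-(triisopropylsilyloxy)benzoyl]tetrahydrofuran-3-carboxylate | COC(=O)[C@H]1COC[C@@H]1C(=O)c1ccc(O[Si](C(C)C)(C(C)C)C(C)C)c(OC)c1 | intermediate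
13 | methyl (3R,4R)-4-{(R)-hydroxy[3-methoxy-4-(triisopropylsilyloxy)phenyl]methyl}tetrahydrofuran-3-carboxylate | COC(=O)[C@H]1COC[C@@H]1[C@@H](O)c1ccc(O[Si](C(C)C)(C(C)C)C(C)C)c(OC)c1 | intermediate
14 | methyl (3R,4R)-4-{(R)-(tert-butyldimethylsilyloxy)[3-methoxy-4-(triisopropylsilyloxy)phenyl]methyl}tetrahydrofuran-3-carboxylate | COC(=O)[C@H]1COC[C@@H]1[C@@H](O[Si](C)(C)C(C)(C)C)c1ccc(O[Si](C(C)C)(C(C)C)C(C)C)c(OC)c1 | intermediate
15 | (3R,4R)-4-{(R)-(tert-butyldimethylsilyloxy)[3-methoxy-4-(triisopropylsilyloxy)phenyl]methyl}-N-methoxy-N-methyltetrahydrofuran-3-carboxamide | CON(C)C(=O)[C@H]1COC[C@@H]1[C@@H](O[Si](C)(C)C(C)(C)C)c1ccc(O[Si](C(C)C)(C(C)C)C(C)C)c(OC)c1 | intermediate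
16 | {(3R,4R)-4-{(R)-(tert-butyldimethylsilyloxy)[3-methoxy-4-(triisopropylsilyloxy)phenyl]methyl}tetrahydrofuran-3-yl}[3-methoxy-4-(triisopropylsilyloxy)phenyl]methanone | COc1cc(C(=O)[C@H]2COC[C@@H]2[C@@H](O[Si](C)(C)C(C)(C)C)c2ccc(O[Si](C(C)C)(C(C)C)C(C)C)c(OC)c2)ccc1O[Si](C(C)C)(C(C)C)C(C)C | intermediate
17 | (S)-{(3R,4R)-4-{(R)-(tert-butyldimethylsilyloxy)[3-methoxy-4-(triisopropylsilyloxy)phenyl]methyl}tetrahydrofuran-3-yl}[3-methoxy-4-(triisopropylsilyloxy)phenyl]methanol | COc1cc([C@@H](O)[C@H]2COC[C@@H]2[C@@H](O[Si](C)(C)C(C)(C)C)c2ccc(O[Si](C(C)C)(C(C)C)C(C)C)c(OC)c2)ccc1O[Si](C(C)C)(C(C)C)C(C)C | intermediate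
18 | (S)-(4-hydroxy-3-methoxyphenyl){(3R,4R)-4-[(R)-hydroxy(4-hydroxy-3-methoxyphenyl)methyl]tetrahydrofuran-3-yl}methanol | COc1cc([C@@H](O)[C@H]2COC[C@@H]2[C@@H](O)c2ccc(O)c(OC)c2)ccc1O | target

**Step count and risks**

Total steps: 14. Longest linear sequence: 12 (steps 1–5 and 8–14; steps 6 and 7 are a two-step side branch that supplies the aryl nucleophile to steps 8 and 12).

Steps most likely to fail:

Step 9 (highest risk): an enzyme hit is needed that accepts this bulky ketone and gives the (R)-carbinol whatever the substrate's own facial bias. Fallback: set out from 12 and use small-molecule catalyst control instead, (S)-Me-CBS ((S)-1-methyl-3,3-diphenyltetrahydro-1H,3H-pyrrolo[1,2-c][1,3,2]oxazaborole) with catecholborane in toluene at −78 °C, to arrive at 13. Should the substrate bias erode the selectivity, the epimer methyl (3R,4R)-4-{(S)-hydroxy[3-methoxy-4-(triisopropylsilyloxy)phenyl]methyl}tetrahydrofuran-3-carboxylate F4 that accompanies it is separated by chromatography and returned to 12 by Dess–Martin oxidation, so material is recycled.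

Step 13: the diastereoselectivity of the CBS reduction on a hindered, α-branched aryl ketone may be modest. Fallback: set out from 16 and desilylate first (TBAF, AcOH, THF) to the small, water-compatible hydroxy ketone (4-hydroxy-3-methoxyphenyl){(3R,4R)-4-[(R)-hydroxy(4-hydroxy-3-methoxyphenyl)methyl]tetrahydrofuran-3-yl}methanone F5. An (S)-selective (Prelog-type) ketoreductase with i-PrOH in pH 7 buffer then reduces F5 directly to the target 18, bypassing 17.

Step 4: the ee and the sense of the desymmetrisation on this oxa-anhydride are not certain. Fallback: set out from 4 and run the methanolysis with whichever pseudoenantiomeric catalyst gives the higher ee, accepting the antipodal cis hemiester (3S,4R)-4-(methoxycarbonyl)tetrahydrofuran-3-carboxylic acid F1. Its acid is then converted with oxalyl chloride into the cis acid chloride methyl (3R,4S)-4-(chlorocarbonyl)tetrahydrofuran-3-carboxylate F2 (not isolated). Negishi coupling of F2 with the arylzinc chloride 11 (made from 9 and ZnCl2 as in step 8) gives the cis keto ester methyl (3R,4S)-4-[3-methoxy-4-(triisopropylsilyloxy)benzoyl]tetrahydrofuran-3-carboxylate F3. Catalytic DBU in CH2Cl2 then epimerises the ketone α-carbon, which is now the more acidic one. Since the other ring centre is inverted this time, the trans product is 12, where the route is rejoined (compounds 5, 6 and 10 are bypassed).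

**Further compounds**

F1 | step 4 | (3S,4R)-4-(methoxycarbonyl)tetrahydrofuran-3-carboxylic acid | OC(=O)[C@@H]1COC[C@@H]1C(=O)OC
F2 | step 4 | methyl (3R,4S)-4-(chlorocarbonyl)tetrahydrofuran-3-carboxylate | ClC(=O)[C@@H]1COC[C@@H]1C(=O)OC
F3 | step 4 | methyl (3R,4S)-4-[3-methoxy-4-(triisopropylsilyloxy)benzoyl]tetrahydrofuran-3-carboxylate | COC(=O)[C@H]1COC[C@H]1C(=O)c1ccc(O[Si](C(C)C)(C(C)C)C(C)C)c(OC)c1
F4 | step 9 | methyl (3R,4R)-4-{(S)-hydroxy[3-methoxy-4-(triisopropylsilyloxy)phenyl]methyl}tetrahydrofuran-3-carboxylate | COC(=O)[C@H]1COC[C@@H]1[C@H](O)c1ccc(O[Si](C(C)C)(C(C)C)C(C)C)c(OC)c1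
F5 | step 13 | (4-hydroxy-3-methoxyphenyl){(3R,4R)-4-[(R)-hydroxy(4-hydroxy-3-methoxyphenyl)methyl]tetrahydrofuran-3-yl}methanone | COc1cc(C(=O)[C@H]2COC[C@@H]2[C@@H](O)c2ccc(O)c(OC)c2)ccc1O
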